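Everything rests on cutting both C–O bonds of the peroxide in ring A (the 1,2-dioxane; ring B is the lactone). The key step exploits that the two peroxide-bearing carbons, quaternary C6 and the CH carbon C3, can both be electrophiles for a single H2O2: C6 as the tertiary carbon of a Sharpless-derived epoxide, C3 as an aldehyde. One operation thus brings in the O–O unit, fixes C6 by inversion and closes ring A as a 1,2-dioxan-3-ol. The precursor is an acyclic C3–C8 epoxy aldehyde whose tertiary oxygen on C4 (O4, later the lactone oxygen) is silylated and whose C8 hydroxyl is free.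

Key step: step 9

Atom labels: C1 lactone carbonyl, C2 its CH2, C3 the O–O-bearing CH, C4 the methyl-bearing carbon that carries O4, C5 the ring CH2, C6 the methyl-bearing peroxide carbon, C7–C18 the chain. Ring compounds 17–31 are named with these locants.
Remark: C3 of 17–19 and 25–28 and C1 of 32 are carried as anomeric mixtures, because each of these centres is later made planar or oxidised.
Remark: hydrogen peroxide is numbered (15) as a reactant of the key step and is used as a dried ethereal solution.

Step 1
Reactants: 1 (R)-lactic acid; 2 pivalaldehyde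
Product: 3 (2R,5R)-2-tert-butyl-5-methyl-1,3-dioxolan-4-one (cis)
Conditions: TsOH·H2O (cat.), H2SO4 (cat.), pentane, reflux, Dean–Stark; recrystallisation from pentane–Et2O at −78 °C
Reagents that add atoms: none
Why: Acid-catalysed acetalisation with azeotropic removal of water should favour the cis-dioxolanone, and crystallisation should leave the (2R,5R) isomer, whose new acetal centre stores the chirality of the lactic acid.

Step 2
Reactants: 4 prenyl acetate
Product: 5 (2E)-4-hydroxy-3-methylbut-2-en-1-yl acetate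
Conditions: SeO2 (cat.), t-BuOOH, salicylic acid (cat.), CH2Cl2, rt
Reagents that add atoms: tert-butyl hydroperoxide, CC(C)(C)OO
Why: Riley allylic oxidation (ene reaction, then 2,3-sigmatropic shift) hydroxylates the methyl group trans to the chain of prenyl-type esters, so the (E)-alcohol should result.

Step 3
Reactants: 5 (2E)-4-hydroxy-3-methylbut-2-en-1-yl acetate
Product: 6 (2E)-4-bromo-3-methylbut-2-en-1-yl acetate
Conditions: CBr4, PPh3, CH2Cl2, 0 °C
Reagents that add atoms: carbon tetrabromide, BrC(Br)(Br)Br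
Why: Appel bromination of a primary allylic alcohol goes by SN2 displacement of the oxyphosphonium group and should leave the alkene geometry and the acetate untouched.

Step 4
Reactants: 3 (2R,5R)-2-tert-butyl-5-methyl-1,3-dioxolan-4-one; 6 (2E)-4-bromo-3-methylbut-2-en-1-yl acetate
Product: 8 (2R,5S)-5-[(2E)-4-acetoxy-2-methylbut-2-en-1-yl]-2-tert-butyl-5-methyl-1,3-dioxolan-4-one, via lithium enolate 7 (not isolated)
Conditions: LiN(i-Pr)2, THF, −78 °C; then 6, −78 to −30 °C
Reagents that add atoms: none
Why: Enolate alkylation with self-regeneration of the stereocentre: the tert-butyl group on the acetal carbon shields one face of the planar enolate, so the allylic bromide should enter trans to it (SN2 at the primary carbon) and set the quaternary centre C4 by net replacement of H with retention.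

Step 5
Reactants: 8 (2R,5S)-5-[(2E)-4-acetoxy-2-methylbut-2-en-1-yl]-2-tert-butyl-5-methyl-1,3-dioxolan-4-one
Product: 9 methyl (2S,4E)-2,6-dihydroxy-2,4-dimethylhex-4-enoate
Conditions: NaOMe (cat.), MeOH, 0 °C to rt
Reagents that add atoms: methanol, CO
Why: Base-catalysed transesterification opens the acylal lactone (the hemiacetal alkoxide then releases pivalaldehyde) and removes the acetate in the same pot, and the quaternary centre cannot epimerise.

Step 6
Reactants: 9 methyl (2S,4E)-2,6-dihydroxy-2,4-dimethylhex-4-enoate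
Product: 11 methyl (2S,4E)-2-[(tert-butyldimethylsilyl)oxy]-2,4-dimethyl-6-[(triethylsilyl)oxy]hex-4-enoate, via primary triethylsilyl ether 10 (not isolated)
Conditions: Et3SiOSO2CF3 (1.0 equiv), 2,6-lutidine, CH2Cl2, −78 °C; then t-BuMe2SiOSO2CF3, −78 to 0 °C
Reagents that add atoms: triethylsilyl trifluoromethanesulfonate, CC[Si](CC)(CC)OS(=O)(=O)C(F)(F)F; tert-butyldimethylsilyl trifluoromethanesulfonate, CC(C)(C)[Si](C)(C)OS(=O)(=O)C(F)(F)F
Why: Silyl triflates silylate alcohols in order of steric access, so the primary allylic hydroxyl should take the labile triethylsilyl group first and the tertiary hydroxyl O4 then the robust tert-butyldimethylsilyl group.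

Step 7
Reactants: 11 methyl (2S,4E)-2-[(tert-butyldimethylsilyl)oxy]-2,4-dimethyl-6-[(triethylsilyl)oxy]hex-4-enoate
Product: 13 (2S,4E)-2-[(tert-butyldimethylsilyl)oxy]-6-hydroxy-2,4-dimethylhex-4-enal, via bis-silyl aldehyde 12 (not isolated)
Conditions: i-Bu2AlH (1.2 equiv), CH2Cl2, −78 °C; then 1 M HCl, THF, 0 °C
Reagents that add atoms: none
Why: Partial reduction of an alpha-silyloxy ester stops at the aluminium hemiacetal at −78 °C, and the acidic work-up that releases the aldehyde should also hydrolyse the primary triethylsilyl ether while the tertiary silyl ether stays.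

Step 8
Reactants: 13 (2S,4E)-2-[(tert-butyldimethylsilyl)oxy]-6-hydroxy-2,4-dimethylhex-4-enal
Product: 14 (2S)-2-[(tert-butyldimethylsilyl)oxy]-3-[(2S,3S)-3-(hydroxymethyl)-2-methyloxiran-2-yl]-2-methylpropanal
Conditions: Ti(O-i-Pr)4, diethyl L-(+)-tartrate, t-BuOOH, 4 Å molecular sieves, CH2Cl2, −20 °C
Reagents that add atoms: tert-butyl hydroperoxide, CC(C)(C)OO
Why: Sharpless asymmetric epoxidation of an (E)-3-methylalk-2-en-1-ol is reagent-controlled, the L-(+)-tartrate complex delivering oxygen to the face that gives the (2S,3S)-epoxy alcohol as with other E-trisubstituted allylic alcohols, and the non-enolisable aldehyde should be a tolerated spectator.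

Step 9
Reactants: 14 (2S)-2-[(tert-butyldimethylsilyl)oxy]-3-[(2S,3S)-3-(hydroxymethyl)-2-methyloxiran-2-yl]-2-methylpropanal; 15 hydrogen peroxide
Product: 17 (4S,6R)-4-[(tert-butyldimethylsilyl)oxy]-6-[(1S)-1,2-dihydroxyethyl]-4,6-dimethyl-1,2-dioxan-3-ol (C3 anomers), via hydroperoxy aldehyde 16 (not isolated)
Conditions: H2O2 (dried Et2O solution, excess), H3PMo12O40 (cat.), Et2O, 0 °C to rt
Reagents that add atoms: hydrogen peroxide (compound 15), OO
Why: The heteropolyacid activates the epoxide oxygen, and H2O2, either free or already bound to the C3 aldehyde as its perhydrate, attacks the tertiary carbon C6 from the side opposite the leaving oxygen; the closest known reactions are the H3PMo12O40-catalysed perhydrolysis of trisubstituted epoxides (attack at the more substituted carbon with inversion) and the spontaneous cyclisation of delta-hydroperoxy aldehydes to 1,2-dioxan-3-ols. Ring A closes in the 6-exo-tet mode when the aldehyde-bound hydroperoxide opens the epoxide, and in the 6-exo-trig mode when free H2O2 opens it first and the C6 hydroperoxide of 16 then adds to the C3 carbonyl; both paths end at 17. The new stereocentre C6 is controlled by the epoxide configuration set in step 8, because the SN2-like opening is stereospecific; C7 keeps its oxygen and C3 forms as an anomeric mixture that is levelled later. The step needs attack at C6 and not at C7, which the ability of the tertiary carbon to carry positive charge under acid catalysis should secure, and it needs a peroxide oxygen and not O4 or the carbonyl oxygen as the nucleophile, which the silyl cap on O4, the high nucleophilicity of hydroperoxide oxygen and the excess of H2O2 are meant to secure.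

Step 10
Reactants: 17 (4S,6R)-4-[(tert-butyldimethylsilyl)oxy]-6-[(1S)-1,2-dihydroxyethyl]-4,6-dimethyl-1,2-dioxan-3-ol
Product: 18 (4S,6R)-4-[(tert-butyldimethylsilyl)oxy]-6-[(1S)-1,2-dihydroxyethyl]-3-methoxy-4,6-dimethyl-1,2-dioxane (C3 anomers)
Conditions: MeOH, (1S)-(+)-10-camphorsulfonic acid (cat.), rt
Reagents that add atoms: methanol, CO
Why: Fischer-type acetal exchange in methanol should replace the anomeric hydroxyl by methoxyl through the C3 cation, the large excess of methanol outcompeting the C7 hydroxyl, and the tertiary silyl ether tolerates the weak acid.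

Step 11
Reactants: 18 (4S,6R)-4-[(tert-butyldimethylsilyl)oxy]-6-[(1S)-1,2-dihydroxyethyl]-3-methoxy-4,6-dimethyl-1,2-dioxane
Product: 19 (4S,6R)-4-[(tert-butyldimethylsilyl)oxy]-3-methoxy-4,6-dimethyl-1,2-dioxane-6-carbaldehyde (C3 anomers)
Conditions: NaIO4, THF–H2O (pH 7 buffer), 0 °C to rt
Reagents that add atoms: none
Why: Periodate glycol cleavage is specific for the vicinal diol and leaves dialkyl peroxides and peroxy acetals alone, so the C7 aldehyde on quaternary C6 should form with no risk of enolisation.

Step 12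
Reactants: 20 11-phenylundecanoic acid
Product: 21 11-phenylundecan-1-ol
Conditions: BH3·THF, THF, 0 °C to rt
Reagents that add atoms: none
Why: Borane reduces carboxylic acids to primary alcohols chemoselectively through the acyloxyborane.

Step 13
Reactants: 21 11-phenylundecan-1-ol
Product: 22 (11-bromoundecyl)benzene
Conditions: CBr4, PPh3, CH2Cl2, 0 °C
Reagents that add atoms: carbon tetrabromide, BrC(Br)(Br)Br
Why: Appel bromination converts the primary alcohol into the bromide by SN2 displacement.

Step 14
Reactants: 22 (11-bromoundecyl)benzene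
Product: 23 (11-phenylundecyl)triphenylphosphonium bromide
Conditions: PPh3, MeCN, reflux
Reagents that add atoms: triphenylphosphine, c1ccc(cc1)P(c1ccccc1)c1ccccc1
Why: SN2 quaternisation of triphenylphosphine by a primary bromide gives the Wittig salt.

Step 15
Reactants: 19 (4S,6R)-4-[(tert-butyldimethylsilyl)oxy]-3-methoxy-4,6-dimethyl-1,2-dioxane-6-carbaldehyde; 23 (11-phenylundecyl)triphenylphosphonium bromide
Product: 25 (4S,6R)-4-[(tert-butyldimethylsilyl)oxy]-3-methoxy-4,6-dimethyl-6-[(1Z)-12-phenyldodec-1-en-1-yl]-1,2-dioxane, via phosphorus ylide 24 (not isolated)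
Conditions: 23, NaN(SiMe3)2 (slight deficit), THF, 0 °C; then 19, −78 °C to rt
Reagents that add atoms: none
Why: Wittig olefination with a non-stabilised ylide should join C7 to the chain as the (Z)-alkene at low temperature, where dialkyl peroxides withstand ylides; the geometry is irrelevant because the alkene is reduced next.

Step 16
Reactants: 25 (4S,6R)-4-[(tert-butyldimethylsilyl)oxy]-3-methoxy-4,6-dimethyl-6-[(1Z)-12-phenyldodec-1-en-1-yl]-1,2-dioxane
Product: 26 (4S,6S)-4-[(tert-butyldimethylsilyl)oxy]-3-methoxy-4,6-dimethyl-6-(12-phenyldodecyl)-1,2-dioxane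
Conditions: KO2CN=NCO2K, AcOH, MeOH–CH2Cl2, 0 °C to rt (repeated charges)
Reagents that add atoms: none
Why: Diimide reduction transfers H2 to the C=C bond through a concerted six-centre transition state and does not cleave O–O bonds, which metal-catalysed hydrogenation would endanger.

Step 17
Reactants: 26 (4S,6S)-4-[(tert-butyldimethylsilyl)oxy]-3-methoxy-4,6-dimethyl-6-(12-phenyldodecyl)-1,2-dioxane
Product: 27 (4S,6S)-3-methoxy-4,6-dimethyl-6-(12-phenyldodecyl)-1,2-dioxan-4-ol
Conditions: Bu4NF, AcOH, THF, rt to 40 °C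
Reagents that add atoms: none
Why: Fluoride cleaves the Si–O bond, and buffering with acetic acid keeps the medium near neutral so that neither the peroxy acetal (acid) nor its C3–H (base, Kornblum–DeLaMare fragmentation) should be attacked.

Step 18
Reactants: 27 (4S,6S)-3-methoxy-4,6-dimethyl-6-(12-phenyldodecyl)-1,2-dioxan-4-ol
Product: 28 (4S,6S)-4-{[dimethyl(prop-2-en-1-yl)silyl]oxy}-3-methoxy-4,6-dimethyl-6-(12-phenyldodecyl)-1,2-dioxane
Conditions: allyl(chloro)dimethylsilane, imidazole, DMF, 0 °C to rt
Reagents that add atoms: allyl(chloro)dimethylsilane, C=CC[Si](C)(C)Cl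
Why: Silylation of the tertiary alcohol with a small chlorosilane and imidazole should place the allylsilane tether on O4.

Step 19
Reactants: 28 (4S,6S)-4-{[dimethyl(prop-2-en-1-yl)silyl]oxy}-3-methoxy-4,6-dimethyl-6-(12-phenyldodecyl)-1,2-dioxane
Product: 30 (3S,4S,6S)-4,6-dimethyl-6-(12-phenyldodecyl)-3-(prop-2-en-1-yl)-1,2-dioxan-4-ol, via methoxysilyl ether 29 (not isolated)
Conditions: Me3SiOSO2CF3 (0.2 equiv), CH2Cl2 (0.005 M), −78 °C; then HF·pyridine, THF, 0 °C
Reagents that add atoms: none
Why: Proposed new method: the silyl triflate ionises the C3 methoxy group to a peroxycarbenium ion, which the allylsilane held on O4 can reach only on the O4 face through a seven-membered SE2' transition state, so the allyl group should arrive cis to O4 (3S) while silicon picks up the methoxide to give 29 and regenerate the silyl triflate, and HF·pyridine then frees O4; the closest known reaction types are the intermolecular Lewis-acid Hosomi–Sakurai allylation of monoperoxy acetals through peroxycarbenium ions and the silicon-tethered allyl transfer from allylsilyl ethers to neighbouring oxocarbenium ions and aldehydes.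

Step 20
Reactants: 30 (3S,4S,6S)-4,6-dimethyl-6-(12-phenyldodecyl)-3-(prop-2-en-1-yl)-1,2-dioxan-4-ol
Product: 32 lactol of plakortolide L (C1 is CH–OH in place of C=O; 3S,4S,6S; C1 anomers), via hydroxy aldehyde 31 (not isolated)
Conditions: O3, CH2Cl2, −78 °C; then Me2S, −78 °C to rt
Reagents that add atoms: ozone, [O-][O+]=O
Why: Ozonolysis cleaves the terminal alkene far faster than it attacks the phenyl ring, dimethyl sulfide reduces the ozonide without touching the dialkyl peroxide, and the aldehyde should be trapped at once by the cis O4 hydroxyl as the five-membered lactol, which shields C3 from beta-elimination.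

Step 21
Reactants: 32 lactol of plakortolide L
Product: 33 plakortolide L
Conditions: 2,2,6,6-tetramethylpiperidin-1-oxyl (cat.), PhI(OAc)2, CH2Cl2, rt
Reagents that add atoms: none
Why: Oxoammonium-mediated oxidation (nitroxyl radical with PhI(OAc)2) converts lactols into lactones without base, which should avoid elimination of the beta-peroxide and completes ring B.

Compound list
1 | (R)-lactic acid | C[C@@H](O)C(=O)O | starting material
2 | pivalaldehyde | CC(C)(C)C=O | starting material
3 | (2R,5R)-2-tert-butyl-5-methyl-1,3-dioxolan-4-one | C[C@H]1O[C@@H](C(C)(C)C)OC1=O | intermediate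
4 | prenyl acetate | CC(C)=CCOC(C)=O | starting material
5 | (2E)-4-hydroxy-3-methylbut-2-en-1-yl acetate | OC/C(C)=C/COC(C)=O | intermediate
6 | (2E)-4-bromo-3-methylbut-2-en-1-yl acetate | BrC/C(C)=C/COC(C)=O | intermediate
7 | lithium (2R)-2-tert-butyl-5-methyl-1,3-dioxol-4-olate (enolate of 3) | CC1=C(O[Li])O[C@H](C(C)(C)C)O1 | intermediate
8 | (2R,5S)-5-[(2E)-4-acetoxy-2-methylbut-2-en-1-yl]-2-tert-butyl-5-methyl-1,3-dioxolan-4-one | C[C@@]1(C/C(C)=C/COC(C)=O)O[C@@H](C(C)(C)C)OC1=O | intermediate
9 | methyl (2S,4E)-2,6-dihydroxy-2,4-dimethylhex-4-enoate | COC(=O)[C@@](C)(O)C/C(C)=C/CO | intermediate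
10 | methyl (2S,4E)-2-hydroxy-2,4-dimethyl-6-[(triethylsilyl)oxy]hex-4-enoate | COC(=O)[C@@](C)(O)C/C(C)=C/CO[Si](CC)(CC)CC | intermediate
11 | methyl (2S,4E)-2-[(tert-butyldimethylsilyl)oxy]-2,4-dimethyl-6-[(triethylsilyl)oxy]hex-4-enoate | COC(=O)[C@@](C)(O[Si](C)(C)C(C)(C)C)C/C(C)=C/CO[Si](CC)(CC)CC | intermediate
12 | (2S,4E)-2-[(tert-butyldimethylsilyl)oxy]-2,4-dimethyl-6-[(triethylsilyl)oxy]hex-4-enal | O=C[C@@](C)(O[Si](C)(C)C(C)(C)C)C/C(C)=C/CO[Si](CC)(CC)CC | intermediate
13 | (2S,4E)-2-[(tert-butyldimethylsilyl)oxy]-6-hydroxy-2,4-dimethylhex-4-enal | O=C[C@@](C)(O[Si](C)(C)C(C)(C)C)C/C(C)=C/CO | intermediate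
14 | (2S)-2-[(tert-butyldimethylsilyl)oxy]-3-[(2S,3S)-3-(hydroxymethyl)-2-methyloxiran-2-yl]-2-methylpropanal | O=C[C@@](C)(O[Si](C)(C)C(C)(C)C)C[C@]1(C)O[C@H]1CO | intermediate
15 | hydrogen peroxide | OO | starting material
16 | (2S,4R,5S)-2-[(tert-butyldimethylsilyl)oxy]-4-hydroperoxy-5,6-dihydroxy-2,4-dimethylhexanal | O=C[C@@](C)(O[Si](C)(C)C(C)(C)C)C[C@@](C)(OO)[C@@H](O)CO | intermediate
17 | (4S,6R)-4-[(tert-butyldimethylsilyl)oxy]-6-[(1S)-1,2-dihydroxyethyl]-4,6-dimethyl-1,2-dioxan-3-ol (C3 anomers) | C[C@]1([C@@H](O)CO)C[C@](C)(O[Si](C)(C)C(C)(C)C)C(O)OO1 | intermediate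
18 | (4S,6R)-4-[(tert-butyldimethylsilyl)oxy]-6-[(1S)-1,2-dihydroxyethyl]-3-methoxy-4,6-dimethyl-1,2-dioxane (C3 anomers) | C[C@]1([C@@H](O)CO)C[C@](C)(O[Si](C)(C)C(C)(C)C)C(OC)OO1 | intermediate
19 | (4S,6R)-4-[(tert-butyldimethylsilyl)oxy]-3-methoxy-4,6-dimethyl-1,2-dioxane-6-carbaldehyde (C3 anomers) | C[C@]1(C=O)C[C@](C)(O[Si](C)(C)C(C)(C)C)C(OC)OO1 | intermediate
20 | 11-phenylundecanoic acid | OC(=O)CCCCCCCCCCc1ccccc1 | starting material
21 | 11-phenylundecan-1-ol | OCCCCCCCCCCCc1ccccc1 | intermediate
22 | (11-bromoundecyl)benzene | BrCCCCCCCCCCCc1ccccc1 | intermediate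
23 | (11-phenylundecyl)triphenylphosphonium bromide | [Br-].c1ccccc1CCCCCCCCCCC[P+](c1ccccc1)(c1ccccc1)c1ccccc1 | intermediate
24 | (11-phenylundecylidene)triphenylphosphorane | c1ccccc1CCCCCCCCCCC=P(c1ccccc1)(c1ccccc1)c1ccccc1 | intermediate
25 | (4S,6R)-4-[(tert-butyldimethylsilyl)oxy]-3-methoxy-4,6-dimethyl-6-[(1Z)-12-phenyldodec-1-en-1-yl]-1,2-dioxane | C[C@]1(/C=C\CCCCCCCCCCc2ccccc2)C[C@](C)(O[Si](C)(C)C(C)(C)C)C(OC)OO1 | intermediate
26 | (4S,6S)-4-[(tert-butyldimethylsilyl)oxy]-3-methoxy-4,6-dimethyl-6-(12-phenyldodecyl)-1,2-dioxane | C[C@]1(CCCCCCCCCCCCc2ccccc2)C[C@](C)(O[Si](C)(C)C(C)(C)C)C(OC)OO1 | intermediate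
27 | (4S,6S)-3-methoxy-4,6-dimethyl-6-(12-phenyldodecyl)-1,2-dioxan-4-ol | C[C@]1(CCCCCCCCCCCCc2ccccc2)C[C@](C)(O)C(OC)OO1 | intermediate
28 | (4S,6S)-4-{[dimethyl(prop-2-en-1-yl)silyl]oxy}-3-methoxy-4,6-dimethyl-6-(12-phenyldodecyl)-1,2-dioxane | C[C@]1(CCCCCCCCCCCCc2ccccc2)C[C@](C)(O[Si](C)(C)CC=C)C(OC)OO1 | intermediate
29 | (3S,4S,6S)-4-{[methoxy(dimethyl)silyl]oxy}-4,6-dimethyl-6-(12-phenyldodecyl)-3-(prop-2-en-1-yl)-1,2-dioxane | C[C@]1(CCCCCCCCCCCCc2ccccc2)C[C@](C)(O[Si](C)(C)OC)[C@H](CC=C)OO1 | intermediate
30 | (3S,4S,6S)-4,6-dimethyl-6-(12-phenyldodecyl)-3-(prop-2-en-1-yl)-1,2-dioxan-4-ol | C[C@]1(CCCCCCCCCCCCc2ccccc2)C[C@](C)(O)[C@H](CC=C)OO1 | intermediate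
31 | [(3S,4S,6S)-4-hydroxy-4,6-dimethyl-6-(12-phenyldodecyl)-1,2-dioxan-3-yl]acetaldehyde | C[C@]1(CCCCCCCCCCCCc2ccccc2)C[C@](C)(O)[C@H](CC=O)OO1 | intermediate
32 | lactol of plakortolide L (C1 is CH–OH; 3S,4S,6S; C1 anomers) | C[C@]1(CCCCCCCCCCCCc2ccccc2)C[C@]2(C)OC(O)C[C@@H]2OO1 | intermediate
33 | plakortolide L (3S,4S,6S) | C[C@]1(CCCCCCCCCCCCc2ccccc2)C[C@]2(C)OC(=O)C[C@@H]2OO1 | target

Total step count: 21.
Longest linear sequence: 17 steps (prenyl acetate 4 to plakortolide L 33: steps 2–11 and 15–21).

Steps most likely to fail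

1. Step 19 (bears the label). What may go wrong: the peroxycarbenium ion may fragment by O–O heterolysis before the tethered allylsilane reaches it, or allyl transfer may take place between molecules and erode the facial control. Fallback with known chemistry: setting out from silyl ether 26, the intermolecular Hosomi–Sakurai substitution of the peroxy acetal (allyltrimethylsilane, SnCl4, CH2Cl2, −78 °C) should give the C3-allyl silyl ether F1 together with its C3 epimer. The 3S epimer would be separated by chromatography and desilylated with Bu4NF/AcOH, which brings the route back at 30.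

2. Step 9. What may go wrong: the carbonyl oxygen, or the hydroxyl of the perhydrate, may open the activated epoxide in a five-membered mode; the aldehyde may be oxidised with migration of C4; or the acid may strip the silyl ether. Fallback: separate the two events. Setting out from hydroxy aldehyde 13, Wittig methylenation (Ph3P=CH2, THF, 0 °C) should give the diene alcohol F2. Sharpless epoxidation under the conditions of step 8 should give the vinyl epoxy alcohol F3. The H2O2/H3PMo12O40 perhydrolysis, now on a substrate without a carbonyl group, should give the hydroxy hydroperoxide F4. Ozonolysis of the vinyl group in acetone–water (no reductant, so the hydroperoxide is kept) should then unveil the C3 aldehyde, which closes onto the C6 hydroperoxide and rejoins the route at 17.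

3. Step 10. What may go wrong: the C3 cation may be captured by the C7 hydroxyl to give a bridged trioxane, or the ring may open under acid, instead of exchanging with methanol. Fallback: setting out from 17, 2,2-dimethoxypropane and methanol with pyridinium p-toluenesulfonate should mask the diol while the anomeric hydroxyl is exchanged, giving the acetonide methyl acetal F5. H5IO6 in ethyl acetate should then hydrolyse the terminal acetonide and cleave the glycol in one pot, rejoining the route at aldehyde 19.

Further compounds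
F1 | step 19 | (3S,4S,6S)-4-[(tert-butyldimethylsilyl)oxy]-4,6-dimethyl-6-(12-phenyldodecyl)-3-(prop-2-en-1-yl)-1,2-dioxane | C[C@]1(CCCCCCCCCCCCc2ccccc2)C[C@](C)(O[Si](C)(C)C(C)(C)C)[C@H](CC=C)OO1
F2 | step 9 | (2E,5S)-5-[(tert-butyldimethylsilyl)oxy]-3,5-dimethylhepta-2,6-dien-1-ol | C=C[C@@](C)(O[Si](C)(C)C(C)(C)C)C/C(C)=C/CO
F3 | step 9 | [(2S,3S)-3-{(2S)-2-[(tert-butyldimethylsilyl)oxy]-2-methylbut-3-en-1-yl}-3-methyloxiran-2-yl]methanol | C=C[C@@](C)(O[Si](C)(C)C(C)(C)C)C[C@]1(C)O[C@H]1CO
F4 | step 9 | (2S,3R,5S)-5-[(tert-butyldimethylsilyl)oxy]-3-hydroperoxy-3,5-dimethylhept-6-ene-1,2-diol | C=C[C@@](C)(O[Si](C)(C)C(C)(C)C)C[C@@](C)(OO)[C@@H](O)CO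
F5 | step 10 | (4S)-4-[(4S,6R)-4-[(tert-butyldimethylsilyl)oxy]-3-methoxy-4,6-dimethyl-1,2-dioxan-6-yl]-2,2-dimethyl-1,3-dioxolane | C[C@]1([C@@H]2COC(C)(C)O2)C[C@](C)(O[Si](C)(C)C(C)(C)C)C(OC)OO1
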